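Assumption: the SMILES is read literally as 2Z,4Z,20Z,38Z and 7S,9R,11S,13R,15S,17R,18R,19S,23R,27R,31R,41S,42S,43R,49R. Locants such as "C19" are target numbers (C1 = lactone C=O, C41 = lactone carbinol). Where a chiral ligand or reagent antipode is named, it is the one that gives the drawn configuration, and the SMILES decides.

## Retrosynthetic overview
1. There is one ring, the 42-membered lactone. It is closed by attack of C41-OH on an activated C1 acyl group, as in thioesterase off-loading, but on a 2,38-diynoic seco-acid.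
2. A single Lindlar hydrogenation after ring closure sets 2Z and 38Z together. One global HF deprotection then gives the target.
3. The seco-acid is cut at C3–C4 (Sonogashira with propiolic acid), C37–C38 (acetylide alkylation, which leaves C41-OH as the only free OH) and C19–C20 (Felkin addition of a (Z)-alkenyllithium).
4. C4–C19 comes from two-directional Ir allylation of propane-1,3-diol to a C2-symmetric dialdehyde, then mono Z-iodo-olefination and allyl/crotylboration.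
5. C20–C37 comes from an allylation/hydroformylation iteration. C38–C50 comes from (R)-propylene oxide, syn-crotylboration and propargylation.

## Route

### Fragment C4–C19

Step 1
Reactants: 1 propane-1,3-diol
Product: 2 (4R,6R)-nona-1,8-diene-4,6-diol
Conditions: allyl acetate (excess), [Ir(cod)Cl]2 (5 mol %), (R)-Cl,MeO-BIPHEP, 4-Cl-3-NO2-C6H3CO2H, Cs2CO3 (cat.), dioxane, 90 °C
Reagents that add atoms: allyl acetate, C=CCOC(C)=O
Why: Two-directional transfer-hydrogenative carbonyl allylation (Krische type) from the alcohol oxidation level sets C9 and C11 under catalyst control, and the minor enantiomer is drained into the meso isomer, so the anti C2 diol is essentially enantiopure.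

Step 2
Reactants: 2 (4R,6R)-nona-1,8-diene-4,6-diol
Product: 4 (3R,5R)-heptane-1,3,5,7-tetraol, via bis-ozonide 3 (not isolated)
Conditions: O3, CH2Cl2, −78 °C; then NaBH4, MeOH, 0 °C
Reagents that add atoms: ozone, [O-][O+]=O
Why: Ozonolysis with reductive work-up trims both allyl groups to 2-hydroxyethyl arms without touching the two carbinol centres.

Step 3
Reactants: 4 (3R,5R)-heptane-1,3,5,7-tetraol
Product: 5 (4S,6R,8R,10S)-trideca-1,12-diene-4,6,8,10-tetraol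
Conditions: allyl acetate, [Ir(cod)Cl]2 (5 mol %), (S)-Cl,MeO-BIPHEP, 4-Cl-3-NO2-C6H3CO2H, Cs2CO3 (cat.), dioxane, 100 °C
Reagents that add atoms: allyl acetate, C=CCOC(C)=O
Why: The Ir catalyst dehydrogenates only primary alcohols, so this site-selective double Krische allylation needs no protection, and the antipodal ligand sets C7 and C13 anti to C9 and C11.

Step 4
Reactants: 5 (4S,6R,8R,10S)-trideca-1,12-diene-4,6,8,10-tetraol
Product: 6 bis-acetonide of 5 (C7/C9 and C11/C13 dioxanes)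
Conditions: Me2C(OMe)2, PPTS, CH2Cl2, rt
Reagents that add atoms: 2,2-dimethoxypropane, COC(C)(C)OC
Why: Exhaustive transketalisation can only pair O7/O9 and O11/O13, which gives the C2-symmetric bis(anti-acetonide).

Step 5
Reactants: 6 bis-acetonide of 5
Product: 8 C2-symmetric C5,C15-dialdehyde, via bis-ozonide 7 (not isolated)
Conditions: O3, CH2Cl2, −78 °C; PPh3, −78 °C → rt
Reagents that add atoms: ozone, [O-][O+]=O
Why: Ozonolysis with PPh3 reduction gives the bis(β-alkoxy aldehyde) under neutral conditions, so no β-elimination occurs.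

Step 6
Reactants: 8 C2-symmetric C5,C15-dialdehyde
Product: 9 (Z)-C4-iodoalkene C15-aldehyde
Conditions: EtPPh3I, n-BuLi, THF; I2, −78 °C; NaHMDS, −20 °C; then this ylide (1 equiv) added to 8 (2 equiv), −78 °C; unreacted 8 recycled
Reagents that add atoms: ethyltriphenylphosphonium iodide, CC[P+](c1ccccc1)(c1ccccc1)c1ccccc1.[I-]; iodine, II
Why: In this Stork–Zhao-type Wittig with Ph3P=C(I)CH3 the two CHO groups are homotopic, so mono-olefination gives one compound, and the α-iodo ylide gives the (Z)-2-iodo-2-alkene (I cis to C6), which fixes the 4Z geometry.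

Step 7
Reactants: 9 (Z)-C4-iodoalkene C15-aldehyde
Product: 11 C15 homoallylic alcohol, via borinate 10 (not isolated)
Conditions: lIpc2B(allyl) [from (−)-α-pinene], Et2O, −78 °C; NaOH, H2O2
Reagents that add atoms: B-allyl-bis(l-isopinocampheyl)borane, C=CCB([C@H]1C[C@H]2C[C@@H]([C@@H]1C)C2(C)C)[C@H]1C[C@H]2C[C@@H]([C@@H]1C)C2(C)C
Why: Brown allylboration through a closed chair transition state sets C15 by reagent control, anti to C13, and the vinyl iodide and acetonides are inert.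

Step 8
Reactants: 11 C15 homoallylic alcohol
Product: 12 C15 TBS ether
Conditions: TBSOTf, 2,6-lutidine, CH2Cl2, 0 °C
Reagents that add atoms: TBSOTf, CC(C)(C)[Si](C)(C)OS(=O)(=O)C(F)(F)F
Why: Standard silylation is used, and the non-chelating OTBS group is wanted later for Felkin control.

Step 9
Reactants: 12 C15 TBS ether
Product: 14 C17 aldehyde, via vicinal diol 13 (not isolated)
Conditions: OsO4 (2 mol %), NaIO4, 2,6-lutidine, dioxane/H2O, rt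
Reagents that add atoms: sodium periodate (O delivered through catalytic OsO4), [Na+].[O-]I(=O)(=O)=O
Why: Johnson–Lemieux cleavage takes the terminal alkene selectively because the trisubstituted vinyl iodide is electron-poor and hindered.

Step 10
Reactants: 14 C17 aldehyde
Product: 16 17,18-anti crotyl adduct, via borinate 15 (not isolated)
Conditions: (E)-2-butene, n-BuLi, KOt-Bu, THF, −78 → −45 °C; (−)-Ipc2BOMe; BF3·OEt2; 14, −78 °C; NaOH, H2O2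
Reagents that add atoms: (E)-but-2-ene, C/C=C/C
Why: In this Brown (E)-crotylboration the E-geometry translates to the 17,18-anti relationship, and the dIpc ligands set the absolute sense (C17 anti to C15).

Step 11
Reactants: 16 17,18-anti crotyl adduct
Product: 17 C15,C17-bis-TBS ether
Conditions: TBSOTf, 2,6-lutidine, CH2Cl2, 0 °C
Reagents that add atoms: TBSOTf, CC(C)(C)[Si](C)(C)OS(=O)(=O)C(F)(F)F
Why: Standard silylation of the hindered secondary alcohol with the triflate is used.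

Step 12
Reactants: 17 C15,C17-bis-TBS ether
Product: 19 C19 aldehyde (C4–C19 fragment), via vicinal diol 18 (not isolated)
Conditions: OsO4 (2 mol %), NaIO4, 2,6-lutidine, dioxane/H2O, rt
Reagents that add atoms: sodium periodate (O delivered through catalytic OsO4), [Na+].[O-]I(=O)(=O)=O
Why: Johnson–Lemieux cleavage under buffered conditions unveils the α-methyl aldehyde without epimerising C18.

### Fragment C20–C37

Step 13
Reactants: 20 7-chloroheptan-1-ol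
Product: 21 (R)-10-chlorodec-1-en-4-ol
Conditions: allyl acetate, [Ir(cod)Cl]2 (2.5 mol %), (S)-Cl,MeO-BIPHEP, 4-Cl-3-NO2-C6H3CO2H, Cs2CO3 (cat.), THF, 100 °C
Reagents that add atoms: allyl acetate, C=CCOC(C)=O
Why: Krische allylation directly from the alcohol sets C31 under catalyst control, and the primary chloride is inert to the catalytic base.

Step 14
Reactants: 21 (R)-10-chlorodec-1-en-4-ol
Product: 22 (6R)-6-(6-chlorohexyl)tetrahydro-2H-pyran-2-ol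
Conditions: Rh(acac)(CO)2 (1 mol %), BIPHEPHOS, CO/H2 (1:1, 10 bar), THF, 60 °C
Reagents that add atoms: carbon monoxide, [C-]#[O+]
Why: Linear-selective hydroformylation adds C27 as the aldehyde, which is trapped as the δ-lactol, giving exactly the 1,5-spacing with no protecting group.

Step 15
Reactants: 22 (6R)-6-(6-chlorohexyl)tetrahydro-2H-pyran-2-ol
Product: 24 (4R,8R)-14-chlorotetradec-1-ene-4,8-diol, via borinate 23 (not isolated)
Conditions: dIpc2B(allyl) [from (+)-α-pinene] (2.5 equiv), Et2O, −78 → −20 °C; NaOH, H2O2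
Reagents that add atoms: B-allyl-bis(d-isopinocampheyl)borane, C=CCB([C@@H]1C[C@@H]2C[C@H]([C@H]1C)C2(C)C)[C@@H]1C[C@@H]2C[C@H]([C@H]1C)C2(C)C
Why: Brown allylboration of the open hydroxy-aldehyde tautomer of the lactol sets C27 purely by reagent control.

Step 16
Reactants: 24 (4R,8R)-14-chlorotetradec-1-ene-4,8-diol
Product: 25 (6R)-6-[(4R)-10-chloro-4-hydroxydecyl]tetrahydro-2H-pyran-2-ol
Conditions: Rh(acac)(CO)2 (1 mol %), BIPHEPHOS, CO/H2 (1:1, 10 bar), THF, 60 °C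
Reagents that add atoms: carbon monoxide, [C-]#[O+]
Why: A second linear hydroformylation adds C23, and the aldehyde is again stored as the lactol with O27.

Step 17
Reactants: 25 (6R)-6-[(4R)-10-chloro-4-hydroxydecyl]tetrahydro-2H-pyran-2-ol
Product: 27 (4R,8R,12R)-18-chlorooctadec-1-ene-4,8,12-triol, via borinate 26 (not isolated)
Conditions: dIpc2B(allyl) (3.5 equiv), Et2O, −78 → −20 °C; NaOH, H2O2
Reagents that add atoms: B-allyl-bis(d-isopinocampheyl)borane, C=CCB([C@@H]1C[C@@H]2C[C@H]([C@H]1C)C2(C)C)[C@@H]1C[C@@H]2C[C@H]([C@H]1C)C2(C)C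
Why: Brown allylboration of the lactol sets C23 by reagent control and completes the R,R,R 1,5,9-triol.

Step 18
Reactants: 27 (4R,8R,12R)-18-chlorooctadec-1-ene-4,8,12-triol
Product: 28 tris-TBS ether of 27
Conditions: TBSOTf (3.6 equiv), 2,6-lutidine, CH2Cl2, 0 °C
Reagents that add atoms: TBSOTf, CC(C)(C)[Si](C)(C)OS(=O)(=O)C(F)(F)F
Why: One silylation protects all three carbinols at once.

Step 19
Reactants: 28 tris-TBS ether of 27
Product: 30 (3R,7R,11R)-17-chloro-3,7,11-tris(TBSO)heptadecanal, via ozonide 29 (not isolated)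
Conditions: O3, CH2Cl2, −78 °C; PPh3
Reagents that add atoms: ozone, [O-][O+]=O
Why: Ozonolysis of the only alkene gives the C21 aldehyde.

Step 20
Reactants: 30 (3R,7R,11R)-17-chloro-3,7,11-tris(TBSO)heptadecanal
Product: 31 (2Z,5R,9R,13R)-19-chloro-2-iodo-5,9,13-tris(TBSO)nonadec-2-ene
Conditions: EtPPh3I, n-BuLi, THF; I2, −78 °C; NaHMDS, −20 °C; 30, −78 °C
Reagents that add atoms: ethyltriphenylphosphonium iodide, CC[P+](c1ccccc1)(c1ccccc1)c1ccccc1.[I-]; iodine, II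
Why: The Stork–Zhao-type Wittig puts I cis to C22, so later stereoretentive metalation delivers the 20Z alkene.

### Fragment C38–C50

Step 21
Reactants: 32 6-bromohex-1-ene; 33 (R)-propylene oxide
Product: 35 (R)-non-8-en-2-ol, via hex-5-enylmagnesium bromide 34 (not isolated)
Conditions: Mg, THF; CuI (10 mol %), 33, −30 °C → 0 °C
Reagents that add atoms: none
Why: Cu-catalysed Grignard opening at the CH2 terminus of the epoxide leaves the chiral-pool centre (C49, R) untouched.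

Step 22
Reactants: 35 (R)-non-8-en-2-ol
Product: 37 (R)-7-hydroxyoctanal, via ozonide 36 (not isolated)
Conditions: O3, CH2Cl2, −78 °C; PPh3
Reagents that add atoms: ozone, [O-][O+]=O
Why: Ozonolysis tolerates the free alcohol, and an eight-membered lactol is not favoured, so the aldehyde stays open.

Step 23
Reactants: 37 (R)-7-hydroxyoctanal
Product: 39 (2R,8R,9R)-9-methylundec-10-ene-2,8-diol, via borinate 38 (not isolated)
Conditions: (Z)-2-butene, n-BuLi, KOt-Bu, THF, −78 → −45 °C; (−)-Ipc2BOMe; BF3·OEt2 (reagent 2.5 equiv); 37, −78 °C; NaOH, H2O2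
Reagents that add atoms: (Z)-but-2-ene, C/C=C\C
Why: In this Brown (Z)-crotylboration the Z-geometry gives the 42,43-syn pair and the dIpc ligands fix its absolute configuration.

Step 24
Reactants: 39 (2R,8R,9R)-9-methylundec-10-ene-2,8-diol
Product: 40 bis-TIPS ether of 39
Conditions: TIPSOTf (2.5 equiv), 2,6-lutidine, CH2Cl2, 0 °C → rt
Reagents that add atoms: TIPSOTf, CC(C)[Si](C(C)C)(C(C)C)OS(=O)(=O)C(F)(F)F
Why: One silylation protects O43 and O49, and TIPS is chosen because it does not undergo 1,3-O→O migration to the C41 alkoxide formed in step 29.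

Step 25
Reactants: 40 bis-TIPS ether of 39
Product: 42 (2S,3R,9R)-2-methyl-3,9-bis(TIPSO)decanal, via ozonide 41 (not isolated)
Conditions: O3, CH2Cl2, −78 °C; PPh3
Reagents that add atoms: ozone, [O-][O+]=O
Why: Neutral ozonolysis gives the C41 aldehyde without epimerising C42.

Step 26
Reactants: 42 (2S,3R,9R)-2-methyl-3,9-bis(TIPSO)decanal
Product: 44 (4S,5R,6R,12R)-5-methyl-6,12-bis(TIPSO)tridec-1-yn-4-ol, via pinacol borate 43 (not isolated)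
Conditions: allenylB(pin), (S)-TRIP (10 mol %), 4 Å MS, toluene, −20 °C; aq. NaHCO3
Reagents that add atoms: allenylboronic acid pinacol ester, C=C=CB1OC(C)(C)C(C)(C)O1
Why: Chiral-phosphoric-acid-catalysed SE2′ propargylation sets C41 by catalyst control in the Felkin (41,42-syn) sense, completing the all-syn triad and leaving C41-OH as the only free hydroxyl.

### Assembly and ring closure

Step 27
Reactants: 31 (2Z,5R,9R,13R)-19-chloro-2-iodo-5,9,13-tris(TBSO)nonadec-2-ene; 19 C19 aldehyde (C4–C19 fragment)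
Product: 47 C4–C37 hexa-TBS bis-acetonide chloride, via alkenyllithium 45 (not isolated), via lithium alkoxide 46 (not isolated)
Conditions: 31 (1.2 equiv), t-BuLi (2.0 equiv per 31), Et2O, −78 °C; 19, −78 °C; TBSOTf, −78 → 0 °C
Reagents that add atoms: TBSOTf, CC(C)(C)[Si](C)(C)OS(=O)(=O)C(F)(F)F
Why: I/Li exchange with retention is followed by Felkin–Anh addition to the 2,3-anti α-methyl-β-silyloxy aldehyde, where Felkin and 1,3-anti polar induction reinforce to give 18,19-syn/17,19-anti (19S), and the alkoxide is silylated in the same flask.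

Step 28
Reactants: 47 C4–C37 hexa-TBS bis-acetonide chloride
Product: 48 C37 primary iodide
Conditions: NaI (10 equiv), NaHCO3, 2-butanone, 80 °C
Reagents that add atoms: sodium iodide, [Na+].[I-]
Why: The Finkelstein exchange is driven by precipitation of NaCl, and silyl ethers, acetonides and the vinyl iodide are unaffected.

Step 29
Reactants: 44 (4S,5R,6R,12R)-5-methyl-6,12-bis(TIPSO)tridec-1-yn-4-ol; 48 C37 primary iodide
Product: 50 C4–C50 iodo-alkynol, via dilithio acetylide-alkoxide 49 (not isolated)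
Conditions: 44 (1.8 equiv), n-BuLi (2.0 equiv per 44), THF, −78 → −20 °C; 48, DMPU, −20 °C → rt
Reagents that add atoms: none
Why: SN2 alkylation of the acetylide–alkoxide dianion occurs at the more nucleophilic carbon, forges C37–C38 and leaves C41-OH free without any protecting-group step.

Step 30
Reactants: 50 C4–C50 iodo-alkynol; 51 propiolic acid
Product: 52 2,38-diynoic seco-acid
Conditions: 51 (3 equiv), Pd(PPh3)4 (10 mol %), DBU (6 equiv), DMSO/THF, rt → 35 °C; cold aq. citric acid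
Reagents that add atoms: none
Why: Copper-free Sonogashira coupling of the propiolate anion, which is neither a Michael acceptor nor prone to decarboxylation at this temperature, replaces the vinyl iodide with retention and gives the (4Z)-enynoic acid directly.

Step 31
Reactants: 52 2,38-diynoic seco-acid
Product: 54 42-membered diyne macrolactone, via mixed anhydride 53 (not isolated)
Conditions: 2,4,6-Cl3C6H2COCl, Et3N, THF, rt; syringe-pump addition to DMAP, toluene (0.5 mM), 40 °C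
Reagents that add atoms: none
Why: In this Yamaguchi macrolactonisation the only free hydroxyl (C41) attacks the activated C1 acyl as in thioesterase off-loading, with retention at C41, and because C2–C3 is still an alkyne no Z→E isomerisation of the activated acyl is possible while two linear alkynes cut the conformational freedom of the chain.

Step 32
Reactants: 54 42-membered diyne macrolactone
Product: 55 fully protected (2Z,4Z,20Z,38Z)-macrolactone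
Conditions: H2 (1 atm), Lindlar catalyst, quinoline, EtOAc/hexane, rt, monitored to 2 equiv H2
Reagents that add atoms: none
Why: Syn semi-hydrogenation of both alkynes in one operation sets 2Z and 38Z, and the trisubstituted alkenes are not reduced on the poisoned catalyst.

Step 33
Reactants: 55 fully protected (2Z,4Z,20Z,38Z)-macrolactone
Product: 56 CNP0392687.2 (target)
Conditions: 48 % aq. HF, MeCN, 0 °C → rt; NaHCO3 quench at 0 °C
Reagents that add atoms: none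
Why: Aqueous HF cleaves the six TBS ethers, the two TIPS ethers and the two strained anti-acetonides in one global deprotection, no stereocentre is touched, and the acidic medium suppresses O41→O43 acyl migration.

## Compound list

1 | propane-1,3-diol | OCCCO | starting material
2 | (4R,6R)-nona-1,8-diene-4,6-diol | C=CC[C@@H](O)C[C@H](O)CC=C | intermediate
3 | bis-ozonide of 2 | C1OC(C[C@@H](O)C[C@H](O)CC2OCOO2)OO1 | intermediate
4 | (3R,5R)-heptane-1,3,5,7-tetraol | OCC[C@@H](O)C[C@H](O)CCO | intermediate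
5 | (4S,6R,8R,10S)-trideca-1,12-diene-4,6,8,10-tetraol (all-anti) | C=CC[C@H](O)C[C@@H](O)C[C@H](O)C[C@@H](O)CC=C | intermediate
6 | bis-acetonide of 5 (O7/O9 and O11/O13) | C=CC[C@H]1C[C@H](C[C@H]2C[C@H](CC=C)OC(C)(C)O2)OC(C)(C)O1 | intermediate
7 | bis-ozonide of 6 | C1OC(C[C@H]2C[C@H](C[C@H]3C[C@H](CC4OCOO4)OC(C)(C)O3)OC(C)(C)O2)OO1 | intermediate
8 | C2-symmetric C5,C15-dialdehyde bis-acetonide | O=CC[C@H]1C[C@H](C[C@H]2C[C@H](CC=O)OC(C)(C)O2)OC(C)(C)O1 | intermediate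
9 | (Z)-C4-iodoalkene C15-aldehyde | C/C(I)=C/C[C@H]1C[C@H](C[C@H]2C[C@H](CC=O)OC(C)(C)O2)OC(C)(C)O1 | intermediate
10 | C15 O-B(lIpc)2 borinate | C/C(I)=C/C[C@H]1C[C@H](C[C@H]2C[C@H](C[C@H](OB([C@H]5C[C@H]6C[C@@H]([C@@H]5C)C6(C)C)[C@H]7C[C@H]8C[C@@H]([C@@H]7C)C8(C)C)CC=C)OC(C)(C)O2)OC(C)(C)O1 | intermediate
11 | C15 homoallylic alcohol (C15 as in target) | C/C(I)=C/C[C@H]1C[C@H](C[C@H]2C[C@H](C[C@H](O)CC=C)OC(C)(C)O2)OC(C)(C)O1 | intermediate
12 | C15 TBS ether | C/C(I)=C/C[C@H]1C[C@H](C[C@H]2C[C@H](C[C@H](O[Si](C)(C)C(C)(C)C)CC=C)OC(C)(C)O2)OC(C)(C)O1 | intermediate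
13 | vicinal diol from 12 | C/C(I)=C/C[C@H]1C[C@H](C[C@H]2C[C@H](C[C@H](O[Si](C)(C)C(C)(C)C)CC(O)CO)OC(C)(C)O2)OC(C)(C)O1 | intermediate
14 | C17 aldehyde | C/C(I)=C/C[C@H]1C[C@H](C[C@H]2C[C@H](C[C@H](O[Si](C)(C)C(C)(C)C)CC=O)OC(C)(C)O2)OC(C)(C)O1 | intermediate
15 | C17 O-B(dIpc)2 borinate | C/C(I)=C/C[C@H]1C[C@H](C[C@H]2C[C@H](C[C@H](O[Si](C)(C)C(C)(C)C)C[C@@H](OB([C@@H]5C[C@@H]6C[C@H]([C@H]5C)C6(C)C)[C@@H]7C[C@@H]8C[C@H]([C@H]7C)C8(C)C)[C@@H](C)C=C)OC(C)(C)O2)OC(C)(C)O1 | intermediate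
16 | 17,18-anti crotyl adduct (C17-OH free) | C/C(I)=C/C[C@H]1C[C@H](C[C@H]2C[C@H](C[C@H](O[Si](C)(C)C(C)(C)C)C[C@@H](O)[C@@H](C)C=C)OC(C)(C)O2)OC(C)(C)O1 | intermediate
17 | C15,C17-bis-TBS ether | C/C(I)=C/C[C@H]1C[C@H](C[C@H]2C[C@H](C[C@H](O[Si](C)(C)C(C)(C)C)C[C@@H](O[Si](C)(C)C(C)(C)C)[C@@H](C)C=C)OC(C)(C)O2)OC(C)(C)O1 | intermediate
18 | vicinal diol from 17 | C/C(I)=C/C[C@H]1C[C@H](C[C@H]2C[C@H](C[C@H](O[Si](C)(C)C(C)(C)C)C[C@@H](O[Si](C)(C)C(C)(C)C)[C@@H](C)C(O)CO)OC(C)(C)O2)OC(C)(C)O1 | intermediate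
19 | C19 aldehyde (C4–C19 fragment) | C/C(I)=C/C[C@H]1C[C@H](C[C@H]2C[C@H](C[C@H](O[Si](C)(C)C(C)(C)C)C[C@@H](O[Si](C)(C)C(C)(C)C)[C@@H](C)C=O)OC(C)(C)O2)OC(C)(C)O1 | intermediate
20 | 7-chloroheptan-1-ol | OCCCCCCCCl | starting material
21 | (R)-10-chlorodec-1-en-4-ol | C=CC[C@H](O)CCCCCCCl | intermediate
22 | (6R)-6-(6-chlorohexyl)tetrahydro-2H-pyran-2-ol (anomers) | OC1CCC[C@@H](CCCCCCCl)O1 | intermediate
23 | C27 O-B(dIpc)2 borinate | C=CC[C@H](OB([C@@H]5C[C@@H]6C[C@H]([C@H]5C)C6(C)C)[C@@H]7C[C@@H]8C[C@H]([C@H]7C)C8(C)C)CCC[C@H](O)CCCCCCCl | intermediate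
24 | (4R,8R)-14-chlorotetradec-1-ene-4,8-diol | C=CC[C@H](O)CCC[C@H](O)CCCCCCCl | intermediate
25 | (6R)-6-[(4R)-10-chloro-4-hydroxydecyl]tetrahydro-2H-pyran-2-ol (anomers) | OC1CCC[C@@H](CCC[C@H](O)CCCCCCCl)O1 | intermediate
26 | C23 O-B(dIpc)2 borinate | C=CC[C@H](OB([C@@H]5C[C@@H]6C[C@H]([C@H]5C)C6(C)C)[C@@H]7C[C@@H]8C[C@H]([C@H]7C)C8(C)C)CCC[C@H](O)CCC[C@H](O)CCCCCCCl | intermediate
27 | (4R,8R,12R)-18-chlorooctadec-1-ene-4,8,12-triol | C=CC[C@H](O)CCC[C@H](O)CCC[C@H](O)CCCCCCCl | intermediate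
28 | tris-TBS ether of 27 | C=CC[C@H](O[Si](C)(C)C(C)(C)C)CCC[C@H](O[Si](C)(C)C(C)(C)C)CCC[C@H](O[Si](C)(C)C(C)(C)C)CCCCCCCl | intermediate
29 | ozonide of 28 | C1OC(C[C@H](O[Si](C)(C)C(C)(C)C)CCC[C@H](O[Si](C)(C)C(C)(C)C)CCC[C@H](O[Si](C)(C)C(C)(C)C)CCCCCCCl)OO1 | intermediate
30 | (3R,7R,11R)-17-chloro-3,7,11-tris(TBSO)heptadecanal | O=CC[C@H](O[Si](C)(C)C(C)(C)C)CCC[C@H](O[Si](C)(C)C(C)(C)C)CCC[C@H](O[Si](C)(C)C(C)(C)C)CCCCCCCl | intermediate
31 | (2Z,5R,9R,13R)-19-chloro-2-iodo-5,9,13-tris(TBSO)nonadec-2-ene (C20–C37 fragment) | C/C(I)=C/C[C@H](O[Si](C)(C)C(C)(C)C)CCC[C@H](O[Si](C)(C)C(C)(C)C)CCC[C@H](O[Si](C)(C)C(C)(C)C)CCCCCCCl | intermediate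
32 | 6-bromohex-1-ene | BrCCCCC=C | starting material
33 | (R)-propylene oxide | C[C@@H]1CO1 | starting material
34 | hex-5-enylmagnesium bromide | C=CCCCC[Mg]Br | intermediate
35 | (R)-non-8-en-2-ol | C=CCCCCC[C@@H](C)O | intermediate
36 | ozonide of 35 | C1OC(CCCCC[C@@H](C)O)OO1 | intermediate
37 | (R)-7-hydroxyoctanal | O=CCCCCC[C@@H](C)O | intermediate
38 | C43 O-B(dIpc)2 borinate | C=C[C@@H](C)[C@H](OB([C@@H]5C[C@@H]6C[C@H]([C@H]5C)C6(C)C)[C@@H]7C[C@@H]8C[C@H]([C@H]7C)C8(C)C)CCCCC[C@@H](C)O | intermediate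
39 | (2R,8R,9R)-9-methylundec-10-ene-2,8-diol | C=C[C@@H](C)[C@H](O)CCCCC[C@@H](C)O | intermediate
40 | bis-TIPS ether of 39 | C=C[C@@H](C)[C@H](O[Si](C(C)C)(C(C)C)C(C)C)CCCCC[C@@H](C)O[Si](C(C)C)(C(C)C)C(C)C | intermediate
41 | ozonide of 40 | C1OC([C@@H](C)[C@H](O[Si](C(C)C)(C(C)C)C(C)C)CCCCC[C@@H](C)O[Si](C(C)C)(C(C)C)C(C)C)OO1 | intermediate
42 | (2S,3R,9R)-2-methyl-3,9-bis(TIPSO)decanal | O=C[C@@H](C)[C@H](O[Si](C(C)C)(C(C)C)C(C)C)CCCCC[C@@H](C)O[Si](C(C)C)(C(C)C)C(C)C | intermediate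
43 | C41 O-B(pin) borate | C#CC[C@@H]([C@@H](C)[C@H](O[Si](C(C)C)(C(C)C)C(C)C)CCCCC[C@@H](C)O[Si](C(C)C)(C(C)C)C(C)C)OB1OC(C)(C)C(C)(C)O1 | intermediate
44 | (4S,5R,6R,12R)-5-methyl-6,12-bis(TIPSO)tridec-1-yn-4-ol (C38–C50 fragment) | C#CC[C@@H]([C@@H](C)[C@H](O[Si](C(C)C)(C(C)C)C(C)C)CCCCC[C@@H](C)O[Si](C(C)C)(C(C)C)C(C)C)O | intermediate
45 | (Z)-alkenyllithium from 31 | C/C([Li])=C/C[C@H](O[Si](C)(C)C(C)(C)C)CCC[C@H](O[Si](C)(C)C(C)(C)C)CCC[C@H](O[Si](C)(C)C(C)(C)C)CCCCCCCl | intermediate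
46 | C19 lithium alkoxide | C/C(I)=C/C[C@H]1C[C@H](C[C@H]2C[C@H](C[C@H](O[Si](C)(C)C(C)(C)C)C[C@@H](O[Si](C)(C)C(C)(C)C)[C@@H](C)[C@H](O[Li])/C(C)=C\C[C@H](O[Si](C)(C)C(C)(C)C)CCC[C@H](O[Si](C)(C)C(C)(C)C)CCC[C@H](O[Si](C)(C)C(C)(C)C)CCCCCCCl)OC(C)(C)O2)OC(C)(C)O1 | intermediate
47 | C4–C37 hexa-TBS bis-acetonide chloride (4Z,20Z) | C/C(I)=C/C[C@H]1C[C@H](C[C@H]2C[C@H](C[C@H](O[Si](C)(C)C(C)(C)C)C[C@@H](O[Si](C)(C)C(C)(C)C)[C@@H](C)[C@H](O[Si](C)(C)C(C)(C)C)/C(C)=C\C[C@H](O[Si](C)(C)C(C)(C)C)CCC[C@H](O[Si](C)(C)C(C)(C)C)CCC[C@H](O[Si](C)(C)C(C)(C)C)CCCCCCCl)OC(C)(C)O2)OC(C)(C)O1 | intermediate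
48 | C37 primary iodide | C/C(I)=C/C[C@H]1C[C@H](C[C@H]2C[C@H](C[C@H](O[Si](C)(C)C(C)(C)C)C[C@@H](O[Si](C)(C)C(C)(C)C)[C@@H](C)[C@H](O[Si](C)(C)C(C)(C)C)/C(C)=C\C[C@H](O[Si](C)(C)C(C)(C)C)CCC[C@H](O[Si](C)(C)C(C)(C)C)CCC[C@H](O[Si](C)(C)C(C)(C)C)CCCCCCI)OC(C)(C)O2)OC(C)(C)O1 | intermediate
49 | dilithio acetylide-alkoxide of 44 | [Li]C#CC[C@@H]([C@@H](C)[C@H](O[Si](C(C)C)(C(C)C)C(C)C)CCCCC[C@@H](C)O[Si](C(C)C)(C(C)C)C(C)C)O[Li] | intermediate
50 | C4–C50 iodo-alkynol (C41-OH free) | C/C(I)=C/C[C@H]1C[C@H](C[C@H]2C[C@H](C[C@H](O[Si](C)(C)C(C)(C)C)C[C@@H](O[Si](C)(C)C(C)(C)C)[C@@H](C)[C@H](O[Si](C)(C)C(C)(C)C)/C(C)=C\C[C@H](O[Si](C)(C)C(C)(C)C)CCC[C@H](O[Si](C)(C)C(C)(C)C)CCC[C@H](O[Si](C)(C)C(C)(C)C)CCCCCCC#CC[C@@H]([C@@H](C)[C@H](O[Si](C(C)C)(C(C)C)C(C)C)CCCCC[C@@H](C)O[Si](C(C)C)(C(C)C)C(C)C)O)OC(C)(C)O2)OC(C)(C)O1 | intermediate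
51 | propiolic acid | C#CC(=O)O | starting material
52 | 2,38-diynoic seco-acid | C/C(C#CC(=O)O)=C/C[C@H]1C[C@H](C[C@H]2C[C@H](C[C@H](O[Si](C)(C)C(C)(C)C)C[C@@H](O[Si](C)(C)C(C)(C)C)[C@@H](C)[C@H](O[Si](C)(C)C(C)(C)C)/C(C)=C\C[C@H](O[Si](C)(C)C(C)(C)C)CCC[C@H](O[Si](C)(C)C(C)(C)C)CCC[C@H](O[Si](C)(C)C(C)(C)C)CCCCCCC#CC[C@@H]([C@@H](C)[C@H](O[Si](C(C)C)(C(C)C)C(C)C)CCCCC[C@@H](C)O[Si](C(C)C)(C(C)C)C(C)C)O)OC(C)(C)O2)OC(C)(C)O1 | intermediate
53 | 2,4,6-trichlorobenzoyl mixed anhydride of 52 | C/C(C#CC(=O)OC(=O)c4c(Cl)cc(Cl)cc4Cl)=C/C[C@H]1C[C@H](C[C@H]2C[C@H](C[C@H](O[Si](C)(C)C(C)(C)C)C[C@@H](O[Si](C)(C)C(C)(C)C)[C@@H](C)[C@H](O[Si](C)(C)C(C)(C)C)/C(C)=C\C[C@H](O[Si](C)(C)C(C)(C)C)CCC[C@H](O[Si](C)(C)C(C)(C)C)CCC[C@H](O[Si](C)(C)C(C)(C)C)CCCCCCC#CC[C@@H]([C@@H](C)[C@H](O[Si](C(C)C)(C(C)C)C(C)C)CCCCC[C@@H](C)O[Si](C(C)C)(C(C)C)C(C)C)O)OC(C)(C)O2)OC(C)(C)O1 | intermediate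
54 | 42-membered diyne macrolactone (protected) | C/C1=C/C[C@H]2C[C@H](C[C@H]3C[C@H](C[C@H](O[Si](C)(C)C(C)(C)C)C[C@@H](O[Si](C)(C)C(C)(C)C)[C@@H](C)[C@H](O[Si](C)(C)C(C)(C)C)/C(C)=C\C[C@H](O[Si](C)(C)C(C)(C)C)CCC[C@H](O[Si](C)(C)C(C)(C)C)CCC[C@H](O[Si](C)(C)C(C)(C)C)CCCCCCC#CC[C@@H]([C@@H](C)[C@H](O[Si](C(C)C)(C(C)C)C(C)C)CCCCC[C@@H](C)O[Si](C(C)C)(C(C)C)C(C)C)OC(=O)C#C1)OC(C)(C)O3)OC(C)(C)O2 | intermediate
55 | fully protected (2Z,4Z,20Z,38Z)-macrolactone | CC1=C/C[C@H]2C[C@H](C[C@H]3C[C@H](C[C@H](O[Si](C)(C)C(C)(C)C)C[C@@H](O[Si](C)(C)C(C)(C)C)[C@@H](C)[C@H](O[Si](C)(C)C(C)(C)C)/C(C)=C\C[C@H](O[Si](C)(C)C(C)(C)C)CCC[C@H](O[Si](C)(C)C(C)(C)C)CCC[C@H](O[Si](C)(C)C(C)(C)C)CCCCCC/C=C\C[C@@H]([C@@H](C)[C@H](O[Si](C(C)C)(C(C)C)C(C)C)CCCCC[C@@H](C)O[Si](C(C)C)(C(C)C)C(C)C)OC(=O)/C=C\1)OC(C)(C)O3)OC(C)(C)O2 | intermediate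
56 | CNP0392687.2 | CC1=C/C[C@H](O)C[C@@H](O)C[C@H](O)C[C@@H](O)C[C@H](O)C[C@@H](O)[C@@H](C)[C@H](O)/C(C)=C\C[C@H](O)CCC[C@H](O)CCC[C@H](O)CCCCCC/C=C\C[C@@H]([C@@H](C)[C@H](O)CCCCC[C@@H](C)O)OC(=O)/C=C\1 | target

## Step count and main risks

Total step count: 33 (12 for C4–C19, 8 for C20–C37, 6 for C38–C50, 7 for assembly).
Longest linear sequence: 19 (steps 1–12, then 27–33).

The three steps most likely to fail are steps 31, 30 and 27.

**Step 31 (ring closure of the ynoyl mixed anhydride at 42 atoms).** DMAP may add to the activated enynoate, or oligomers may form. The fallback sets out from 50 and comes back at 55.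
- The acyl terminus is installed at the alkene oxidation level and closed through a thioester.
- Pd(0)-catalysed Stille coupling of 50 with (Z)-3-(tributylstannyl)acrylic acid gives the (2Z,4Z)-dienoic seco-acid F9.
- 2,2′-Dipyridyl disulfide and PPh3 convert it into the S-(2-pyridyl) thioester F10.
- AgOTf in dilute toluene, with no nucleophilic catalyst and with the thiolate removed as its silver salt, closes the ring to the dienoate macrolactone that still carries the C38 alkyne F11.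
- Lindlar semi-hydrogenation of that single alkyne returns 55.

**Step 30 (Sonogashira coupling of a hindered (Z)-2-iodoalkene with free propiolic acid).** The coupling may be slow or the acid may decarboxylate. The fallback sets out from 50 and comes back at 52. It builds C1 from CO2 instead.
- Pd/Cu coupling of 50 with trimethylsilylacetylene (Et3N) gives the silyl enyne F7.
- K2CO3/MeOH gives the terminal enyne F8.
- Double deprotonation (n-BuLi, 2.1 equiv, now safe because no vinyl iodide is left) and a CO2 quench return 52.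

**Step 27 (facial selectivity at C19, and possible Li/I scrambling with the C4 iodide).** The fallback sets out from 16 and 31 and comes back at 47. It sets C19 by a hydroxyl-directed C–H bond formation instead of a C–C bond formation.
- 16 is silylated with TESOTf to the C17 triethylsilyl ether F1.
- Johnson–Lemieux cleavage gives the aldehyde F2.
- Addition of 45 gives the C19-epimeric allylic alcohols F3.
- Dess–Martin oxidation gives the (Z)-enone F4.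
- Buffered HF·pyridine removes only the TES group to give the β-hydroxy enone F5.
- Me4NBH(OAc)3 delivers hydride intramolecularly (Evans–Saksena) to give the 17,19-anti diol F6.
- Double silylation with TBSOTf returns 47.

## Further compounds

F1 | step 27 | C17 triethylsilyl ether of 16 | C/C(I)=C/C[C@H]1C[C@H](C[C@H]2C[C@H](C[C@H](O[Si](C)(C)C(C)(C)C)C[C@@H](O[Si](CC)(CC)CC)[C@@H](C)C=C)OC(C)(C)O2)OC(C)(C)O1
F2 | step 27 | C19 aldehyde with C17-OTES | C/C(I)=C/C[C@H]1C[C@H](C[C@H]2C[C@H](C[C@H](O[Si](C)(C)C(C)(C)C)C[C@@H](O[Si](CC)(CC)CC)[C@@H](C)C=O)OC(C)(C)O2)OC(C)(C)O1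
F3 | step 27 | C19-epimeric allylic alcohols | C/C(I)=C/C[C@H]1C[C@H](C[C@H]2C[C@H](C[C@H](O[Si](C)(C)C(C)(C)C)C[C@@H](O[Si](CC)(CC)CC)[C@@H](C)C(O)/C(C)=C\C[C@H](O[Si](C)(C)C(C)(C)C)CCC[C@H](O[Si](C)(C)C(C)(C)C)CCC[C@H](O[Si](C)(C)C(C)(C)C)CCCCCCCl)OC(C)(C)O2)OC(C)(C)O1
F4 | step 27 | C19 (Z)-enone with C17-OTES | C/C(I)=C/C[C@H]1C[C@H](C[C@H]2C[C@H](C[C@H](O[Si](C)(C)C(C)(C)C)C[C@@H](O[Si](CC)(CC)CC)[C@@H](C)C(=O)/C(C)=C\C[C@H](O[Si](C)(C)C(C)(C)C)CCC[C@H](O[Si](C)(C)C(C)(C)C)CCC[C@H](O[Si](C)(C)C(C)(C)C)CCCCCCCl)OC(C)(C)O2)OC(C)(C)O1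
F5 | step 27 | C17-hydroxy C19 (Z)-enone | C/C(I)=C/C[C@H]1C[C@H](C[C@H]2C[C@H](C[C@H](O[Si](C)(C)C(C)(C)C)C[C@@H](O)[C@@H](C)C(=O)/C(C)=C\C[C@H](O[Si](C)(C)C(C)(C)C)CCC[C@H](O[Si](C)(C)C(C)(C)C)CCC[C@H](O[Si](C)(C)C(C)(C)C)CCCCCCCl)OC(C)(C)O2)OC(C)(C)O1
F6 | step 27 | 17,19-anti diol | C/C(I)=C/C[C@H]1C[C@H](C[C@H]2C[C@H](C[C@H](O[Si](C)(C)C(C)(C)C)C[C@@H](O)[C@@H](C)[C@H](O)/C(C)=C\C[C@H](O[Si](C)(C)C(C)(C)C)CCC[C@H](O[Si](C)(C)C(C)(C)C)CCC[C@H](O[Si](C)(C)C(C)(C)C)CCCCCCCl)OC(C)(C)O2)OC(C)(C)O1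
F7 | step 30 | C2-trimethylsilyl (4Z)-enyne | C/C(C#C[Si](C)(C)C)=C/C[C@H]1C[C@H](C[C@H]2C[C@H](C[C@H](O[Si](C)(C)C(C)(C)C)C[C@@H](O[Si](C)(C)C(C)(C)C)[C@@H](C)[C@H](O[Si](C)(C)C(C)(C)C)/C(C)=C\C[C@H](O[Si](C)(C)C(C)(C)C)CCC[C@H](O[Si](C)(C)C(C)(C)C)CCC[C@H](O[Si](C)(C)C(C)(C)C)CCCCCCC#CC[C@@H]([C@@H](C)[C@H](O[Si](C(C)C)(C(C)C)C(C)C)CCCCC[C@@H](C)O[Si](C(C)C)(C(C)C)C(C)C)O)OC(C)(C)O2)OC(C)(C)O1
F8 | step 30 | terminal (4Z)-enyne | C/C(C#C)=C/C[C@H]1C[C@H](C[C@H]2C[C@H](C[C@H](O[Si](C)(C)C(C)(C)C)C[C@@H](O[Si](C)(C)C(C)(C)C)[C@@H](C)[C@H](O[Si](C)(C)C(C)(C)C)/C(C)=C\C[C@H](O[Si](C)(C)C(C)(C)C)CCC[C@H](O[Si](C)(C)C(C)(C)C)CCC[C@H](O[Si](C)(C)C(C)(C)C)CCCCCCC#CC[C@@H]([C@@H](C)[C@H](O[Si](C(C)C)(C(C)C)C(C)C)CCCCC[C@@H](C)O[Si](C(C)C)(C(C)C)C(C)C)O)OC(C)(C)O2)OC(C)(C)O1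
F9 | step 31 | (2Z,4Z)-dienoic 38-ynoic seco-acid | OC(=O)/C=C\C(C)=C/C[C@H]1C[C@H](C[C@H]2C[C@H](C[C@H](O[Si](C)(C)C(C)(C)C)C[C@@H](O[Si](C)(C)C(C)(C)C)[C@@H](C)[C@H](O[Si](C)(C)C(C)(C)C)/C(C)=C\C[C@H](O[Si](C)(C)C(C)(C)C)CCC[C@H](O[Si](C)(C)C(C)(C)C)CCC[C@H](O[Si](C)(C)C(C)(C)C)CCCCCCC#CC[C@@H]([C@@H](C)[C@H](O[Si](C(C)C)(C(C)C)C(C)C)CCCCC[C@@H](C)O[Si](C(C)C)(C(C)C)C(C)C)O)OC(C)(C)O2)OC(C)(C)O1
F10 | step 31 | S-(2-pyridyl) thioester of F9 | O=C(Sc4ccccn4)/C=C\C(C)=C/C[C@H]1C[C@H](C[C@H]2C[C@H](C[C@H](O[Si](C)(C)C(C)(C)C)C[C@@H](O[Si](C)(C)C(C)(C)C)[C@@H](C)[C@H](O[Si](C)(C)C(C)(C)C)/C(C)=C\C[C@H](O[Si](C)(C)C(C)(C)C)CCC[C@H](O[Si](C)(C)C(C)(C)C)CCC[C@H](O[Si](C)(C)C(C)(C)C)CCCCCCC#CC[C@@H]([C@@H](C)[C@H](O[Si](C(C)C)(C(C)C)C(C)C)CCCCC[C@@H](C)O[Si](C(C)C)(C(C)C)C(C)C)O)OC(C)(C)O2)OC(C)(C)O1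
F11 | step 31 | (2Z,4Z)-dienoate macrolactone with C38 alkyne | CC1=C/C[C@H]2C[C@H](C[C@H]3C[C@H](C[C@H](O[Si](C)(C)C(C)(C)C)C[C@@H](O[Si](C)(C)C(C)(C)C)[C@@H](C)[C@H](O[Si](C)(C)C(C)(C)C)/C(C)=C\C[C@H](O[Si](C)(C)C(C)(C)C)CCC[C@H](O[Si](C)(C)C(C)(C)C)CCC[C@H](O[Si](C)(C)C(C)(C)C)CCCCCCC#CC[C@@H]([C@@H](C)[C@H](O[Si](C(C)C)(C(C)C)C(C)C)CCCCC[C@@H](C)O[Si](C(C)C)(C(C)C)C(C)C)OC(=O)/C=C\1)OC(C)(C)O3)OC(C)(C)O2
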